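The pyranone ring C is cut at C3–C4 and O1–C2. This uses the fact that the C4 carbonyl carbon sits on ring A at C4a, ortho to the C8a–O1 oxygen. Ring A with C4 and O1 is therefore a salicylaldehyde, and C3–C2 with ring B is an aroyl sulfoxonium ylide. One Cp*Rh(III)-catalysed operation activates the formyl C–H, inserts the ylide-derived carbene and cyclodehydrates to the flavone. Both partners come from one phenol: salicylaldehyde 4 (5-benzyloxy-2-hydroxy-4-methoxy) is also O-methylated and converted into ylide 9. C3 is oxygenated and methylated afterwards, and the two benzyl ethers are removed last.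

Key step: step 6

Remark: the target has no stereogenic element, so no enantiomer has to be selected; 4-(benzyloxy)-3-methoxybenzaldehyde (O-benzylvanillin) is taken as a commercial material.

Step 1
Reactants: 1 4-(benzyloxy)-3-methoxybenzaldehyde
Product: 3 4-(benzyloxy)-3-methoxyphenol, via aryl formate 2 (not isolated)
Conditions: mCPBA, CH2Cl2, 0 °C to rt; aq. NaHCO3 wash; then K2CO3 (cat.), MeOH, rt
Reagents that add atoms: mCPBA (3-chloroperoxybenzoic acid), OOC(=O)c1cccc(Cl)c1
Why: Baeyer–Villiger (Dakin-type) oxidation, in which the electron-rich aryl group migrates in the Criegee adduct to give the aryl formate, which base-catalysed methanolysis cleaves to the phenol while the ethers stay untouched.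

Step 2
Reactants: 3 4-(benzyloxy)-3-methoxyphenol
Product: 4 5-(benzyloxy)-2-hydroxy-4-methoxybenzaldehyde
Conditions: MgCl2, Et3N, (CH2O)n, MeCN, reflux; aq. HCl work-up
Reagents that add atoms: paraformaldehyde (as formaldehyde), C=O
Why: Casnati–Skattebøl ortho-formylation, in which the magnesium phenoxide delivers formaldehyde only to an ortho carbon, here the open C6 (para to the methoxy group) and not C2 between OH and OMe, and a second formaldehyde oxidises the salicyl alcohol by hydride transfer.

Step 3
Reactants: 4 5-(benzyloxy)-2-hydroxy-4-methoxybenzaldehyde (the share not reserved for step 6)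
Product: 5 5-(benzyloxy)-2,4-dimethoxybenzaldehyde
Conditions: MeI, K2CO3, DMF, rt to 40 °C
Reagents that add atoms: iodomethane, CI
Why: Williamson ether synthesis on the only acidic group, the phenol, whose potassium salt in DMF should be alkylated despite its hydrogen bond to the formyl oxygen.

Step 4
Reactants: 5 5-(benzyloxy)-2,4-dimethoxybenzaldehyde
Product: 6 5-(benzyloxy)-2,4-dimethoxybenzoic acid
Conditions: NaClO2, NaH2PO4, 2-methyl-2-butene, t-BuOH/THF/H2O, 0 °C to rt
Reagents that add atoms: sodium chlorite, [Na+].[O-]Cl=O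
Why: Pinnick oxidation, in which chlorous acid adds to the aldehyde and fragments to the acid, while the alkene traps the hypochlorous acid before it can chlorinate the electron-rich ring.

Step 5
Reactants: 6 5-(benzyloxy)-2,4-dimethoxybenzoic acid; 7 trimethylsulfoxonium iodide
Product: 9 1-[5-(benzyloxy)-2,4-dimethoxyphenyl]-2-[dimethyl(oxo)-λ6-sulfanylidene]ethan-1-one, via acid chloride 8 (not isolated)
Conditions: (COCl)2, DMF (cat.), CH2Cl2, 0 °C to rt, evaporate; then added to 7 (3 equiv), KOtBu (3 equiv), THF, reflux then 0 °C to rt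
Reagents that add atoms: oxalyl chloride, O=C(Cl)C(=O)Cl (chlorine of 8 only; none of its atoms remain in 9)
Why: Acid chloride formation followed by C-acylation of dimethylsulfoxonium methylide (the Corey–Chaykovsky reagent), where a second equivalent of the methylide deprotonates the acylsulfoxonium salt to the stabilised β-keto ylide and inverse addition into excess methylide should suppress double acylation.

Step 6
Reactants: 4 5-(benzyloxy)-2-hydroxy-4-methoxybenzaldehyde; 9 1-[5-(benzyloxy)-2,4-dimethoxyphenyl]-2-[dimethyl(oxo)-λ6-sulfanylidene]ethan-1-one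
Product: 12 6-(benzyloxy)-2-[5-(benzyloxy)-2,4-dimethoxyphenyl]-7-methoxy-4H-chromen-4-one, via 1,3-diketone 10 (not isolated), via 2-hydroxyflavanone hemiketal 11 (not isolated)
Conditions: [Cp*RhCl2]2 (2.5 mol%), AgSbF6 (10 mol%), NaOAc (50 mol%), AcOH (1 equiv), DCE, 80 °C, N2
Reagents that add atoms: none
Why: The phenoxide of 4 binds Cp*Rh(III) and acetate-assisted cleavage of the neighbouring formyl C–H gives a five-membered acyl rhodacycle, to which ylide 9 adds through carbon and loses dimethyl sulfoxide to form a rhodium carbene; migratory insertion of the acyl group into this carbene makes C3–C4, and protonolysis frees diketone 10 and the catalyst. The closest known reaction type is the Rh(III)-catalysed, chelation-assisted aldehyde C–H annulation of salicylaldehydes with sulfoxonium ylides as carbene surrogates, which gives chromones. The single new ring, pyranone ring C, closes by 6-exo-trig addition of the phenol oxygen to the B-ring carbonyl (O1–C2) to give hemiketal 11, which should lose water under the acetic acid buffer to the aromatic 4-pyranone. No stereocentre is formed, since the C2 centre of 11 is transient. The step needs chemoselectivity for the formyl C–H over aryl C–H bonds and carbene insertion ahead of decarbonylation of the acyl–rhodium species, and both are secured by the ortho phenoxide chelate, which places only the formyl hydrogen within reach of the metal and holds the acyl ligand at a moderate temperature. The regiochemistry of ring closure is fixed by connectivity, because the B-ring carbonyl is the only one the phenol can reach through a six-membered transition state.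

Step 7
Reactants: 12 6-(benzyloxy)-2-[5-(benzyloxy)-2,4-dimethoxyphenyl]-7-methoxy-4H-chromen-4-one
Product: 15 6-(benzyloxy)-2-[5-(benzyloxy)-2,4-dimethoxyphenyl]-3-hydroxy-7-methoxy-4H-chromen-4-one, via 3-lithioflavone 13 (not isolated), via C3 dimethyl boronate 14 (not isolated)
Conditions: LDA, THF, −78 °C; B(OMe)3, −78 to 0 °C; AcOH, 30% aq. H2O2, 0 °C to rt
Reagents that add atoms: hydrogen peroxide, OO (the C3 oxygen); LDA, [Li+].CC(C)[N-]C(C)C (lithium of 13 only); trimethyl borate, COB(OC)OC (boron group of 14 only)
Why: Deprotonation of the flavone C3–H, the only sp2 C–H alpha to the pyranone carbonyl, followed by electrophilic borylation and boronate oxidation with 1,2-migration from boron to oxygen should give the flavonol, the low temperature keeping the 3-lithio species from ring opening and the benzylic ether C–H bonds from metalation.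

Step 8
Reactants: 15 6-(benzyloxy)-2-[5-(benzyloxy)-2,4-dimethoxyphenyl]-3-hydroxy-7-methoxy-4H-chromen-4-one
Product: 16 6-(benzyloxy)-2-[5-(benzyloxy)-2,4-dimethoxyphenyl]-3,7-dimethoxy-4H-chromen-4-one
Conditions: MeI, K2CO3, acetone, reflux
Reagents that add atoms: iodomethane, CI
Why: Williamson O-methylation of the 3-hydroxyl, the only acidic group left in the molecule.

Step 9
Reactants: 16 6-(benzyloxy)-2-[5-(benzyloxy)-2,4-dimethoxyphenyl]-3,7-dimethoxy-4H-chromen-4-one
Product: 17 6-hydroxy-2-(5-hydroxy-2,4-dimethoxyphenyl)-3,7-dimethoxy-4H-chromen-4-one (6,5'-dihydroxy-3,7,2',4'-tetramethoxyflavone)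
Conditions: H2 (1 atm), 10% Pd/C, THF/MeOH, rt
Reagents that add atoms: none
Why: Palladium-catalysed hydrogenolysis should cleave both benzylic C–O bonds, while the tetrasubstituted C2=C3 bond of the 3-methoxyflavone and the methyl ethers are expected to resist hydrogen at ambient pressure.

Compound list
1 | 4-(benzyloxy)-3-methoxybenzaldehyde (O-benzylvanillin) | COc1cc(C=O)ccc1OCc1ccccc1 | starting material
2 | 4-(benzyloxy)-3-methoxyphenyl formate | COc1cc(OC=O)ccc1OCc1ccccc1 | intermediate (not isolated)
3 | 4-(benzyloxy)-3-methoxyphenol | COc1cc(O)ccc1OCc1ccccc1 | intermediate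
4 | 5-(benzyloxy)-2-hydroxy-4-methoxybenzaldehyde | COc1cc(O)c(C=O)cc1OCc1ccccc1 | intermediate
5 | 5-(benzyloxy)-2,4-dimethoxybenzaldehyde | COc1cc(OC)c(C=O)cc1OCc1ccccc1 | intermediate
6 | 5-(benzyloxy)-2,4-dimethoxybenzoic acid | COc1cc(OC)c(C(=O)O)cc1OCc1ccccc1 | intermediate
7 | trimethylsulfoxonium iodide | C[S+](C)(C)=O.[I-] | starting material
8 | 5-(benzyloxy)-2,4-dimethoxybenzoyl chloride | COc1cc(OC)c(C(=O)Cl)cc1OCc1ccccc1 | intermediate (not isolated)
9 | 1-[5-(benzyloxy)-2,4-dimethoxyphenyl]-2-[dimethyl(oxo)-λ6-sulfanylidene]ethan-1-one | COc1cc(OC)c(C(=O)C=S(C)(C)=O)cc1OCc1ccccc1 | intermediate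
10 | 1-[5-(benzyloxy)-2-hydroxy-4-methoxyphenyl]-3-[5-(benzyloxy)-2,4-dimethoxyphenyl]propane-1,3-dione | COc1cc(O)c(C(=O)CC(=O)c2cc(OCc3ccccc3)c(OC)cc2OC)cc1OCc1ccccc1 | intermediate (not isolated)
11 | 6-(benzyloxy)-2-[5-(benzyloxy)-2,4-dimethoxyphenyl]-2-hydroxy-7-methoxychroman-4-one (racemic at C2) | COc1cc2OC(O)(c3cc(OCc4ccccc4)c(OC)cc3OC)CC(=O)c2cc1OCc1ccccc1 | intermediate (not isolated)
12 | 6-(benzyloxy)-2-[5-(benzyloxy)-2,4-dimethoxyphenyl]-7-methoxy-4H-chromen-4-one (6,5'-bis(benzyloxy)-7,2',4'-trimethoxyflavone) | COc1cc(OC)c(-c2cc(=O)c3cc(OCc4ccccc4)c(OC)cc3o2)cc1OCc1ccccc1 | intermediate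
13 | 3-lithio derivative of 12 | COc1cc(OC)c(-c2oc3cc(OC)c(OCc4ccccc4)cc3c(=O)c2[Li])cc1OCc1ccccc1 | intermediate (not isolated)
14 | 3-(dimethoxyboryl) derivative of 12 | COc1cc(OC)c(-c2oc3cc(OC)c(OCc4ccccc4)cc3c(=O)c2B(OC)OC)cc1OCc1ccccc1 | intermediate (not isolated)
15 | 6-(benzyloxy)-2-[5-(benzyloxy)-2,4-dimethoxyphenyl]-3-hydroxy-7-methoxy-4H-chromen-4-one | COc1cc(OC)c(-c2oc3cc(OC)c(OCc4ccccc4)cc3c(=O)c2O)cc1OCc1ccccc1 | intermediate
16 | 6-(benzyloxy)-2-[5-(benzyloxy)-2,4-dimethoxyphenyl]-3,7-dimethoxy-4H-chromen-4-one | COc1cc(OC)c(-c2oc3cc(OC)c(OCc4ccccc4)cc3c(=O)c2OC)cc1OCc1ccccc1 | intermediate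
17 | 6-hydroxy-2-(5-hydroxy-2,4-dimethoxyphenyl)-3,7-dimethoxy-4H-chromen-4-one (no stereocentre) | COc1cc(OC)c(-c2oc3cc(OC)c(O)cc3c(=O)c2OC)cc1O | target

Total step count: 9. Longest linear sequence: 9 steps (1 → 3 → 4 → 5 → 6 → 9 → 12 → 15 → 16 → 17); the salicylaldehyde partner 4 joins at step 6 after two steps from 1.

Steps most likely to fail

Step 6: the acyl–rhodium intermediate may decarbonylate, the ylide may be consumed by carbonyl-directed ortho C–H activation of its own aroyl ring, or the electron-rich, ortho-substituted partners may turn over too slowly. The fallback builds the same flavone by the classical chalcone route and sets out from 4. Excess MeMgBr in THF should add to the formyl group to give the carbinol 4-(benzyloxy)-2-(1-hydroxyethyl)-5-methoxyphenol F1. MnO2 in CH2Cl2 should oxidise the benzylic alcohol to 1-[5-(benzyloxy)-2-hydroxy-4-methoxyphenyl]ethan-1-one F2. Claisen–Schmidt condensation of this ketone with aldehyde 5 (KOH, EtOH, rt) should give (E)-1-[5-(benzyloxy)-2-hydroxy-4-methoxyphenyl]-3-[5-(benzyloxy)-2,4-dimethoxyphenyl]prop-2-en-1-one F3. Catalytic iodine in DMSO at 120 °C should then close and dehydrogenate the chalcone, so the fallback returns to the route at 12.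

Step 7: C3 metalation may be incomplete, or the 3-lithiated pyranone may ring-open before the borate traps it. The fallback oxidises the C2=C3 bond instead of metalating it and sets out from 12. Dimethyldioxirane in acetone/CH2Cl2 should give the epoxide 6-(benzyloxy)-2-[5-(benzyloxy)-2,4-dimethoxyphenyl]-2,3-epoxy-7-methoxychroman-4-one F4. Catalytic p-TsOH should open it at the acetal-like C2 and tautomerise it to the flavonol, so the fallback returns to the route at 15.

Step 5: the acid chloride may acylate the product ylide a second time, or be hydrolysed during transfer. The fallback uses a less reactive acyl donor and sets out from 6. MeI and K2CO3 in DMF should give methyl 5-(benzyloxy)-2,4-dimethoxybenzoate F5. Heating this ester with dimethylsulfoxonium methylide (from 7 and KOtBu in refluxing THF) should give the ylide by acyl substitution, since a methyl ester cannot acylate the stabilised product, and the fallback returns to the route at 9.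

Further compounds
F1 | step 6 | 4-(benzyloxy)-2-(1-hydroxyethyl)-5-methoxyphenol (racemic) | COc1cc(O)c(C(C)O)cc1OCc1ccccc1
F2 | step 6 | 1-[5-(benzyloxy)-2-hydroxy-4-methoxyphenyl]ethan-1-one | COc1cc(O)c(C(C)=O)cc1OCc1ccccc1
F3 | step 6 | (E)-1-[5-(benzyloxy)-2-hydroxy-4-methoxyphenyl]-3-[5-(benzyloxy)-2,4-dimethoxyphenyl]prop-2-en-1-one | COc1cc(O)c(C(=O)/C=C/c2cc(OCc3ccccc3)c(OC)cc2OC)cc1OCc1ccccc1
F4 | step 7 | 6-(benzyloxy)-2-[5-(benzyloxy)-2,4-dimethoxyphenyl]-2,3-epoxy-7-methoxychroman-4-one (racemic, cis-fused oxirane; one enantiomer drawn) | COc1cc(OC)c(cc1OCc1ccccc1)[C@]12O[C@H]1C(=O)c1cc(OCc3ccccc3)c(OC)cc1O2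
F5 | step 5 | methyl 5-(benzyloxy)-2,4-dimethoxybenzoate | COC(=O)c1cc(OCc2ccccc2)c(OC)cc1OC
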